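The plan rests on opening the resorcinol ring at C3–C4 and C6–C1. That splits it into a three-carbon nucleophile, C4–C5–C6 with the side chain on C5 (a 2-alkylallyl unit), and a three-carbon bis-electrophile, C1–C2–C3 with both oxygens (a malonyl unit); joining them gives a cyclohexenedione that is simply the keto tautomer of the arene. One Lewis-acid operation therefore acylates a 2-alkylallylsilane twice with malonyl dichloride, closes the ring and delivers the unprotected resorcinol. The precursor is an allyltrimethylsilane bearing a heptadec-16-ynyl chain on its central carbon; the terminal alkyne is a masked methyl ketone, hydrated last.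

Key step: step 3

Remark: ring atoms are numbered C1 (OH), C2, C3 (OH), C4, C5 (side chain), C6; octadec-17-ynoic acid 1, Grignard reagent 3 and malonyl dichloride 6 are taken as purchased materials.

Step 1
Reactants: 1 octadec-17-ynoic acid
Product: 2 methyl octadec-17-ynoate
Conditions: MeOH, H2SO4 (cat.), reflux
Reagents that add atoms: methanol, CO
Why: Fischer esterification of an unhindered fatty acid in excess methanol is driven to completion by mass action, and an isolated terminal alkyne is inert to catalytic Brønsted acid when no soft metal is present.

Step 2
Reactants: 2 methyl octadec-17-ynoate; 3 (trimethylsilyl)methylmagnesium chloride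
Product: 5 trimethyl(2-methylidenenonadec-18-yn-1-yl)silane, via bis(silylmethyl)carbinol 4 (not isolated)
Conditions: 3 (5 equiv), anhydrous CeCl3 (5 equiv), THF, −78 °C to rt; aq. NH4Cl; crude 4, SiO2, CH2Cl2, rt
Reagents that add atoms: none
Why: The organocerium reagent formed from 3 and CeCl3 is nucleophilic but weakly basic, so it should add twice to the ester without stalling at the enolisable α-silyl ketone, and the symmetrical β-hydroxysilane 4 then undergoes acid-promoted Peterson elimination on silica, leaving the second silyl group as the allylsilane; the excess of 3 allows for the equivalent consumed by the acetylenic C–H, which is restored on quenching.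

Step 3
Reactants: 5 trimethyl(2-methylidenenonadec-18-yn-1-yl)silane; 6 malonyl dichloride
Product: 9 5-(heptadec-16-yn-1-yl)benzene-1,3-diol, via keto acid chloride 7 (not isolated), via cyclohexenedione 8 (not isolated)
Conditions: 6 (2 equiv), TiCl4 (2.2 equiv), CH2Cl2 (high dilution), −78 °C; 5 and 2,6-di-tert-butyl-4-methylpyridine (1.2 equiv) in CH2Cl2 by syringe pump; −78 to −20 °C; MeOH quench; K2CO3, MeOH, rt; aq. HCl
Reagents that add atoms: none
Why: Proposed new method: TiCl4 activates one acyl chloride of 6, the methylidene carbon of 5 attacks it (bond C3–C4) and the resulting β-silyl tertiary cation loses Me3SiCl, giving the transposed 1,1-disubstituted alkene 7; its new methylidene carbon then attacks the second, chelation-activated acyl chloride (bond C6–C1), the ring cation at C5 loses a proton to give 8, and twofold enolisation to arene 9 renders the sequence irreversible. The closest known reaction types are the Lewis-acid SE2′ acylation of allylsilanes by acid chlorides, the intramolecular Darzens–Nenitzescu acylation of alkenes and the twofold C-acylation of enol ethers by malonyl dichloride, none of which has been used to join an allylsilane and a malonyl unit into an arene. The one ring formed, the carbocycle C1–C6, closes in a 6-endo-trig mode at the alkene, because Markovnikov attack places the charge on the tertiary ring carbon C5 whereas 5-exo closure would need a primary cation. No stereocentre is created. The step needs site control in the first acylation, which the β-silicon effect provides, chemoselectivity over the remote alkyne, which rests on the far lower π-nucleophilicity of a terminal alkyne than of an allylsilane or a 1,1-dialkylethene, and cyclisation in preference to a second intermolecular acylation, which slow addition of 5 to excess 6 at high dilution and −78 °C favours. The hindered pyridine traps HCl that would otherwise protodesilylate unreacted 5, and the methanolic K2CO3 work-up destroys excess 6 and cleaves any aryl malonate formed by O-acylation of 9.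

Step 4
Reactants: 9 5-(heptadec-16-yn-1-yl)benzene-1,3-diol
Product: 10 Hansfordiol B, 17-(3,5-dihydroxyphenyl)heptadecan-2-one
Conditions: Ph3PAuNTf2 (2 mol %), MeOH/H2O (10:1), 60 °C
Reagents that add atoms: water, O
Why: Monovalent gold activates the terminal alkyne toward Markovnikov attack by methanol or water, which are present in vast excess over the phenols, and the enol or enol ether so formed should collapse to the methyl ketone (gold-catalysed alkyne hydration).

Compound list
1 | octadec-17-ynoic acid | C#CCCCCCCCCCCCCCCCC(=O)O | starting material
2 | methyl octadec-17-ynoate | C#CCCCCCCCCCCCCCCCC(=O)OC | intermediate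
3 | (trimethylsilyl)methylmagnesium chloride | C[Si](C)(C)C[Mg]Cl | starting material
4 | 1-(trimethylsilyl)-2-[(trimethylsilyl)methyl]nonadec-18-yn-2-ol | C#CCCCCCCCCCCCCCCCC(O)(C[Si](C)(C)C)C[Si](C)(C)C | intermediate (not isolated)
5 | trimethyl(2-methylidenenonadec-18-yn-1-yl)silane | C#CCCCCCCCCCCCCCCCC(=C)C[Si](C)(C)C | intermediate
6 | malonyl dichloride (propanedioyl dichloride) | O=C(Cl)CC(=O)Cl | starting material
7 | 5-methylidene-3-oxodocos-21-ynoyl chloride | C#CCCCCCCCCCCCCCCCC(=C)CC(=O)CC(=O)Cl | intermediate (not isolated)
8 | 5-(heptadec-16-yn-1-yl)cyclohex-4-ene-1,3-dione | C#CCCCCCCCCCCCCCCCC1=CC(=O)CC(=O)C1 | intermediate (not isolated)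
9 | 5-(heptadec-16-yn-1-yl)benzene-1,3-diol | C#CCCCCCCCCCCCCCCCc1cc(O)cc(O)c1 | intermediate
10 | Hansfordiol B, 17-(3,5-dihydroxyphenyl)heptadecan-2-one | CC(=O)CCCCCCCCCCCCCCCc1cc(O)cc(O)c1 | target

Total step count: 4
Longest linear sequence: 4 steps (1 to 2 to 5 to 9 to 10)

Steps most likely to fail

1. Step 3 (Proposed new method). The ring-closing acylation may be slower than capture of the keto acid chloride by a second molecule of allylsilane, liberated acid may protodesilylate the allylsilane, malonyl dichloride may self-condense, or the electron-rich arene may be acylated further. The fallback uses the classical Michael–Claisen and aromatisation route to 5-alkylresorcinols, sets out from 2 and comes back at 9. Ester 2 would be reduced (i-Bu2AlH, CH2Cl2, −78 °C) to octadec-17-ynal F1. Wittig reaction with 1-(triphenylphosphoranylidene)propan-2-one (toluene, 90 °C) should give (E)-henicos-3-en-20-yn-2-one F2. Michael addition of dimethyl malonate followed by Claisen ring closure (NaOMe, MeOH, reflux) should give racemic methyl 6-(heptadec-16-yn-1-yl)-2-hydroxy-4-oxocyclohex-2-ene-1-carboxylate F3. Enol bromination and dehydrobromination (Br2, 1 equiv, DMF, 0 to 80 °C; the enol reacts far faster than the alkyne) should give methyl 2-(heptadec-16-yn-1-yl)-4,6-dihydroxybenzoate F4. Saponification and decarboxylation (aq. NaOH, reflux; then HCl) returns to 9.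

2. Step 2. Enolisation of the transient α-silyl ketone may stop the sequence after one addition if the CeCl3 is not rigorously dry, and the acetylide formed from the terminal alkyne may consume reagent or add to carbonyl intermediates. The fallback replaces double addition and elimination by single addition and carbonyl methylenation, sets out from 2 and comes back at 5. Me3SiCH2Li (3 equiv, pentane/THF, −78 to 0 °C; buffered NH4Cl quench) adds once, because the α-silyl ketone is protected as its enolate, and should give 1-(trimethylsilyl)nonadec-18-yn-2-one F5. Wittig methylenation (Ph3PCH3Br, KHMDS, THF, 0 °C to rt, excess ylide) then gives 5.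

3. Step 4. The cationic gold catalyst may be deactivated by reduction or by binding to the resorcinol, or the activated alkyne may be captured by a phenol oxygen or an arene carbon of another molecule instead of by solvent. The fallback masks the phenols and uses mercury catalysis, sets out from 9 and comes back at 10. Acetylation (Ac2O, pyridine, rt) should give 5-(heptadec-16-yn-1-yl)-1,3-phenylene diacetate F6. Hydration with divalent mercury (Hg(OTf)2, 5 mol %, H2O, MeCN/CH2Cl2, rt) should give 5-(16-oxoheptadecyl)-1,3-phenylene diacetate F7. Methanolysis (K2CO3, MeOH, rt) then gives 10.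

Further compounds
F1 | step 3 | octadec-17-ynal | C#CCCCCCCCCCCCCCCCC=O
F2 | step 3 | (E)-henicos-3-en-20-yn-2-one | CC(=O)/C=C/CCCCCCCCCCCCCCCC#C
F3 | step 3 | methyl 6-(heptadec-16-yn-1-yl)-2-hydroxy-4-oxocyclohex-2-ene-1-carboxylate (racemic) | COC(=O)C1C(CCCCCCCCCCCCCCCC#C)CC(=O)C=C1O
F4 | step 3 | methyl 2-(heptadec-16-yn-1-yl)-4,6-dihydroxybenzoate | COC(=O)c1c(O)cc(O)cc1CCCCCCCCCCCCCCCC#C
F5 | step 2 | 1-(trimethylsilyl)nonadec-18-yn-2-one | C#CCCCCCCCCCCCCCCCC(=O)C[Si](C)(C)C
F6 | step 4 | 5-(heptadec-16-yn-1-yl)-1,3-phenylene diacetate | CC(=O)Oc1cc(CCCCCCCCCCCCCCCC#C)cc(OC(C)=O)c1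
F7 | step 4 | 5-(16-oxoheptadecyl)-1,3-phenylene diacetate | CC(=O)CCCCCCCCCCCCCCCc1cc(OC(C)=O)cc(OC(C)=O)c1
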